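The route rests on the aldol retron of the carbocycle (isochromene numbering): C8 ketone, quaternary C7 (methyl, aroyloxy) and acetoxy-bearing C6. The C6–C7 bond closes this ring by intramolecular aldol addition of the α-aroyloxy ketone enolate to a C6 aldehyde, the aldolate being acetylated in the flask. The precursor is a monocyclic tetrahydropyran in which the C4a=C8a alkene of the target is temporarily saturated (C4a–H, C8a–SePh); these centres, relayed from C3 by conjugate addition/selenenylation, block the wrong enolisation and steer C6 and C7. Selenoxide elimination then restores the alkene, so the hindered ester and the acetate are both in place before the ring is complete.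

Key step: step 10

Remark: atoms are numbered as in the isochromene skeleton of the target (C1, O2, C3, C4, C4a, C5–C8, C8a); "TBS-everninate" stands for 2-[(tert-butyldimethylsilyl)oxy]-4-methoxy-6-methylbenzoate.
Assumption: 2-hydroxy-4-methoxy-6-methylbenzoic acid and the THF solution of (1,3-dioxolan-2-ylmethyl)magnesium bromide are taken as purchasable; the configuration at C7 before step 10 is immaterial because the enolate of the key step is planar there.

Step 1
Reactants: 1 (E)-but-2-enal; 2 allyltributylstannane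
Product: 3 (S,E)-hepta-1,5-dien-4-ol
Conditions: (S)-BINOL (20 mol %), Ti(OiPr)4 (10 mol %), 4 Å MS, CH2Cl2, −20 °C; aq. NaHCO3
Reagents that add atoms: none
Why: Keck asymmetric allylation, in which the BINOL–titanium Lewis acid should deliver the allyl group to one face of the aldehyde carbonyl (1,2-addition) and so set C3 as S under catalyst control.

Step 2
Reactants: 3 (S,E)-hepta-1,5-dien-4-ol; 4 2,3-dibromoprop-1-ene
Product: 5 (S,E)-4-[(2-bromoprop-2-en-1-yl)oxy]hepta-1,5-diene
Conditions: NaH, Bu4NI (cat.), THF/DMF, 0 °C to rt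
Reagents that add atoms: none
Why: Williamson etherification, the alkoxide displacing only the allylic bromide (SN2) while the vinylic bromide and C3 stay untouched.

Step 3
Reactants: 6 ethyl (S)-lactate
Product: 7 (S)-2-hydroxy-N-methoxy-N-methylpropanamide
Conditions: MeNH(OMe)·HCl, i-PrMgCl, THF, −20 to 0 °C
Reagents that add atoms: N,O-dimethylhydroxylamine hydrochloride, CNOC.Cl
Why: Weinreb amide formation by attack of the magnesium amide on the ester at low temperature, which does not engage the lactate stereocentre.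

Step 4
Reactants: 8 2-hydroxy-4-methoxy-6-methylbenzoic acid
Product: 10 2-[(tert-butyldimethylsilyl)oxy]-4-methoxy-6-methylbenzoic acid, via bis-silyl derivative 9 (not isolated)
Conditions: TBSCl (2.2 equiv), imidazole, DMF, rt; then K2CO3, THF/H2O, rt; citric acid work-up
Reagents that add atoms: tert-butyldimethylsilyl chloride, CC(C)(C)[Si](C)(C)Cl
Why: silylation of phenol and acid followed by selective hydrolysis of the labile silyl ester should leave only the phenol masked for the later organometallic and enolate steps.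

Step 5
Reactants: 7 (S)-2-hydroxy-N-methoxy-N-methylpropanamide; 10 2-[(tert-butyldimethylsilyl)oxy]-4-methoxy-6-methylbenzoic acid
Product: 11 (R)-1-[methoxy(methyl)amino]-1-oxopropan-2-yl TBS-everninate
Conditions: PPh3, DIAD, THF, 0 °C to rt
Reagents that add atoms: none
Why: Mitsunobu esterification, in which the carboxylate attacks the activated lactate carbon (SN2, inversion to R) and so avoids acyl substitution at the hindered 2,6-disubstituted benzoyl carbon.

Step 6
Reactants: 5 (S,E)-4-[(2-bromoprop-2-en-1-yl)oxy]hepta-1,5-diene; 11 (R)-1-[methoxy(methyl)amino]-1-oxopropan-2-yl TBS-everninate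
Product: 13 (2R)-4-({[(4S,5E)-hepta-1,5-dien-4-yl]oxy}methyl)-3-oxopent-4-en-2-yl TBS-everninate, via vinyllithium 12 (not isolated)
Conditions: t-BuLi (2.05 equiv), Et2O, −78 °C; then 11 in THF, −78 °C; aq. NH4Cl
Reagents that add atoms: none
Why: bromine–lithium exchange followed by Weinreb ketone synthesis, the chelated tetrahedral adduct stopping at the ketone and the 2,6-disubstituted aryl ester being too hindered to compete.

Step 7
Reactants: 13 (2R)-4-({[(4S,5E)-hepta-1,5-dien-4-yl]oxy}methyl)-3-oxopent-4-en-2-yl TBS-everninate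
Product: 14 (2R)-1-oxo-1-{(6S)-6-[(E)-prop-1-en-1-yl]-5,6-dihydro-2H-pyran-3-yl}propan-2-yl TBS-everninate
Conditions: second-generation Grubbs catalyst (5 mol %), CH2Cl2 (5 mM), 40 °C
Reagents that add atoms: none
Why: ring-closing metathesis, the catalyst loading on the terminal allyl alkene and closing onto the 1,1-disubstituted enone alkene to the six-membered ether ring faster than it engages the internal propenyl group.

Step 8
Reactants: 14 (2R)-1-oxo-1-{(6S)-6-[(E)-prop-1-en-1-yl]-5,6-dihydro-2H-pyran-3-yl}propan-2-yl TBS-everninate; 15 (1,3-dioxolan-2-ylmethyl)magnesium bromide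
Product: 17 (2R)-1-{(3S,4S,6S)-4-[(1,3-dioxolan-2-yl)methyl]-3-(phenylselanyl)-6-[(E)-prop-1-en-1-yl]tetrahydro-2H-pyran-3-yl}-1-oxopropan-2-yl TBS-everninate, via silyl enol ether 16 (not isolated)
Conditions: CuBr·SMe2 (10 mol %), Me3SiCl, THF, −78 °C; then PhSeCl (1.0 equiv), −78 °C
Reagents that add atoms: benzeneselenenyl chloride, Cl[Se]c1ccccc1
Why: copper-catalysed conjugate addition with silyl trapping and selenenylation of the enol silane, the nucleophile adding axially at C4a anti to the C3 substituent (as with 5-substituted cyclohexenones) and selenium entering C8a anti to the new chain, so that C4a–H, C8a–Se and the propenyl group should share one face.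

Step 9
Reactants: 17 (2R)-1-{(3S,4S,6S)-4-[(1,3-dioxolan-2-yl)methyl]-3-(phenylselanyl)-6-[(E)-prop-1-en-1-yl]tetrahydro-2H-pyran-3-yl}-1-oxopropan-2-yl TBS-everninate
Product: 18 (2R)-1-oxo-1-{(3S,4S,6S)-4-(2-oxoethyl)-3-(phenylselanyl)-6-[(E)-prop-1-en-1-yl]tetrahydro-2H-pyran-3-yl}propan-2-yl TBS-everninate
Conditions: HCl (1 M aq.), THF, 0 °C to rt
Reagents that add atoms: water, O
Why: acid hydrolysis of the dioxolane, which should release an ordinary saturated aldehyde (C4a is sp3, so C5 is not vinylogously acidic) while the aryl silyl ether, the selenide and both ester-type groups tolerate dilute acid.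

Step 10
Reactants: 18 (2R)-1-oxo-1-{(3S,4S,6S)-4-(2-oxoethyl)-3-(phenylselanyl)-6-[(E)-prop-1-en-1-yl]tetrahydro-2H-pyran-3-yl}propan-2-yl TBS-everninate
Product: 21 (3S,4aS,6S,7S,8aS)-6-acetoxy-7-methyl-8-oxo-8a-(phenylselanyl)-3-[(E)-prop-1-en-1-yl]octahydro-1H-isochromen-7-yl TBS-everninate, via lithium enolate 19 (not isolated), via lithium aldolate 20 (not isolated)
Conditions: LiN(SiMe3)2 (1.1 equiv), THF, −78 °C; then Ac2O, DMAP, −78 to −20 °C
Reagents that add atoms: acetic anhydride, CC(=O)OC(C)=O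
Why: LiN(SiMe3)2 removes the only α-hydrogen of the ketone (C7–H, acidified by the acyloxy group; C8a carries selenium, so neither the other enolate nor β-elimination of the ring oxygen can arise) to give the lithium-chelated (Z)-enolate 19, which adds to the tethered aldehyde, and aldolate 20 is acetylated before it can revert. This is an ordinary intramolecular lithium-enolate aldol addition, and the cyclohexanone ring closes in the 6-(enolendo)-exo-trig mode through a closed chair-like transition state in which lithium bridges the enolate and aldehyde oxygens. The new ring is cis-fused to the tetrahydropyran chair (propenyl equatorial, C4a chain axial, C8a acyl equatorial), so C6 can reach only one face of the enolate, and the C4a and C8a centres from step 8 thereby fix the absolute configuration at C7. Lithium bridging puts the C6 oxygen axial and the enolate geometry puts the aroyloxy group equatorial and the methyl group axial, which makes C6–O and C7–O cis and places both on the face of C4a–H, i.e. 6S,7S. The step needs ketone enolisation beside an enolisable aldehyde and no O-to-O acyl shift in the aldolate: the aldehyde enolate has no productive ring closure and equilibrates, and the 2,6-disubstituted aroyl group is too hindered to migrate.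

Step 11
Reactants: 21 (3S,4aS,6S,7S,8aS)-6-acetoxy-7-methyl-8-oxo-8a-(phenylselanyl)-3-[(E)-prop-1-en-1-yl]octahydro-1H-isochromen-7-yl TBS-everninate
Product: 23 (3S,6S,7S)-6-acetoxy-7-methyl-8-oxo-3-[(E)-prop-1-en-1-yl]-3,4,5,6,7,8-hexahydro-1H-isochromen-7-yl TBS-everninate, via selenoxide 22 (not isolated)
Conditions: H2O2 (30 % aq.), pyridine, CH2Cl2, 0 °C to rt
Reagents that add atoms: none
Why: selenide oxidation and selenoxide syn-elimination, which should run toward the cis C4a–H (elimination toward the oxygen-bearing C1 is disfavoured) and so restore the tetrasubstituted C4a=C8a enone and erase both temporary centres without base.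

Step 12
Reactants: 23 (3S,6S,7S)-6-acetoxy-7-methyl-8-oxo-3-[(E)-prop-1-en-1-yl]-3,4,5,6,7,8-hexahydro-1H-isochromen-7-yl TBS-everninate
Product: 24 (3S,6S,7S)-6-acetoxy-7-methyl-8-oxo-3-[(E)-prop-1-en-1-yl]-3,4,5,6,7,8-hexahydro-1H-isochromen-7-yl 2-hydroxy-4-methoxy-6-methylbenzoate
Conditions: Bu4NF, AcOH (1:1), THF, 0 °C
Reagents that add atoms: none
Why: fluoride cleavage of the aryl silyl ether, buffered with acetic acid so that the acetate, the hindered aryl ester and the γ-acidic enone are not exposed to base.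

Compound list
1 | (E)-but-2-enal | C/C=C/C=O | starting material
2 | allyltributylstannane | C=CC[Sn](CCCC)(CCCC)CCCC | starting material
3 | (S,E)-hepta-1,5-dien-4-ol | C/C=C/[C@@H](O)CC=C | intermediate
4 | 2,3-dibromoprop-1-ene | C=C(Br)CBr | starting material
5 | (S,E)-4-[(2-bromoprop-2-en-1-yl)oxy]hepta-1,5-diene | C/C=C/[C@@H](OCC(Br)=C)CC=C | intermediate
6 | ethyl (S)-lactate | C[C@H](O)C(=O)OCC | starting material
7 | (S)-2-hydroxy-N-methoxy-N-methylpropanamide | C[C@H](O)C(=O)N(C)OC | intermediate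
8 | 2-hydroxy-4-methoxy-6-methylbenzoic acid | Cc1cc(OC)cc(O)c1C(=O)O | starting material
9 | tert-butyldimethylsilyl 2-[(tert-butyldimethylsilyl)oxy]-4-methoxy-6-methylbenzoate | Cc1cc(OC)cc(O[Si](C)(C)C(C)(C)C)c1C(=O)O[Si](C)(C)C(C)(C)C | intermediate
10 | 2-[(tert-butyldimethylsilyl)oxy]-4-methoxy-6-methylbenzoic acid | Cc1cc(OC)cc(O[Si](C)(C)C(C)(C)C)c1C(=O)O | intermediate
11 | (R)-1-[methoxy(methyl)amino]-1-oxopropan-2-yl TBS-everninate | C[C@@H](OC(=O)c1c(C)cc(OC)cc1O[Si](C)(C)C(C)(C)C)C(=O)N(C)OC | intermediate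
12 | {3-[(4S,5E)-hepta-1,5-dien-4-yloxy]prop-1-en-2-yl}lithium | C/C=C/[C@@H](OCC([Li])=C)CC=C | intermediate
13 | (2R)-4-({[(4S,5E)-hepta-1,5-dien-4-yl]oxy}methyl)-3-oxopent-4-en-2-yl TBS-everninate | C/C=C/[C@@H](OCC(=C)C(=O)[C@@H](C)OC(=O)c1c(C)cc(OC)cc1O[Si](C)(C)C(C)(C)C)CC=C | intermediate
14 | (2R)-1-oxo-1-{(6S)-6-[(E)-prop-1-en-1-yl]-5,6-dihydro-2H-pyran-3-yl}propan-2-yl TBS-everninate | C/C=C/[C@@H]1CC=C(CO1)C(=O)[C@@H](C)OC(=O)c1c(C)cc(OC)cc1O[Si](C)(C)C(C)(C)C | intermediate
15 | (1,3-dioxolan-2-ylmethyl)magnesium bromide | Br[Mg]CC1OCCO1 | starting material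
16 | trimethylsilyl enol ether (C8=C8a, geometry undefined) of the conjugate adduct, C3 S, C4a S, C7 R | C/C=C/[C@@H]1C[C@@H](CC2OCCO2)C(CO1)=C(O[Si](C)(C)C)[C@@H](C)OC(=O)c1c(C)cc(OC)cc1O[Si](C)(C)C(C)(C)C | intermediate
17 | (2R)-1-{(3S,4S,6S)-4-[(1,3-dioxolan-2-yl)methyl]-3-(phenylselanyl)-6-[(E)-prop-1-en-1-yl]tetrahydro-2H-pyran-3-yl}-1-oxopropan-2-yl TBS-everninate | C/C=C/[C@@H]1C[C@@H](CC2OCCO2)[C@]([Se]c2ccccc2)(CO1)C(=O)[C@@H](C)OC(=O)c1c(C)cc(OC)cc1O[Si](C)(C)C(C)(C)C | intermediate
18 | (2R)-1-oxo-1-{(3S,4S,6S)-4-(2-oxoethyl)-3-(phenylselanyl)-6-[(E)-prop-1-en-1-yl]tetrahydro-2H-pyran-3-yl}propan-2-yl TBS-everninate | C/C=C/[C@@H]1C[C@@H](CC=O)[C@]([Se]c2ccccc2)(CO1)C(=O)[C@@H](C)OC(=O)c1c(C)cc(OC)cc1O[Si](C)(C)C(C)(C)C | intermediate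
19 | lithium (Z)-enolate of 18 (C7=C8, O–Li cis to the aroyloxy group) | C/C=C/[C@@H]1C[C@@H](CC=O)[C@]([Se]c2ccccc2)(CO1)/C([O-])=C(\C)OC(=O)c1c(C)cc(OC)cc1O[Si](C)(C)C(C)(C)C.[Li+] | intermediate
20 | lithium (3S,4aR,6S,7S,8aS)-7-methyl-8-oxo-8a-(phenylselanyl)-3-[(E)-prop-1-en-1-yl]-7-(TBS-everninoyloxy)octahydro-1H-isochromen-6-olate | C/C=C/[C@@H]1C[C@@H]2[C@@](CO1)([Se]c1ccccc1)C(=O)[C@@](C)(OC(=O)c1c(C)cc(OC)cc1O[Si](C)(C)C(C)(C)C)[C@@H]([O-])C2.[Li+] | intermediate
21 | (3S,4aS,6S,7S,8aS)-6-acetoxy-7-methyl-8-oxo-8a-(phenylselanyl)-3-[(E)-prop-1-en-1-yl]octahydro-1H-isochromen-7-yl TBS-everninate | C/C=C/[C@@H]1C[C@@H]2[C@@](CO1)([Se]c1ccccc1)C(=O)[C@@](C)(OC(=O)c1c(C)cc(OC)cc1O[Si](C)(C)C(C)(C)C)[C@@H](OC(C)=O)C2 | intermediate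
22 | selenoxide of 21 (configuration at selenium undefined) | C/C=C/[C@@H]1C[C@@H]2[C@@](CO1)([Se](=O)c1ccccc1)C(=O)[C@@](C)(OC(=O)c1c(C)cc(OC)cc1O[Si](C)(C)C(C)(C)C)[C@@H](OC(C)=O)C2 | intermediate
23 | (3S,6S,7S)-6-acetoxy-7-methyl-8-oxo-3-[(E)-prop-1-en-1-yl]-3,4,5,6,7,8-hexahydro-1H-isochromen-7-yl TBS-everninate | C/C=C/[C@@H]1CC2=C(CO1)C(=O)[C@@](C)(OC(=O)c1c(C)cc(OC)cc1O[Si](C)(C)C(C)(C)C)[C@@H](OC(C)=O)C2 | intermediate
24 | (3S,6S,7S)-6-acetoxy-7-methyl-8-oxo-3-[(E)-prop-1-en-1-yl]-3,4,5,6,7,8-hexahydro-1H-isochromen-7-yl 2-hydroxy-4-methoxy-6-methylbenzoate | C/C=C/[C@@H]1CC2=C(CO1)C(=O)[C@@](C)(OC(=O)c1c(C)cc(OC)cc1O)[C@@H](OC(C)=O)C2 | target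

Total step count: 12. Longest linear sequence: 9 steps (1, 2, 6, 7, 8, 9, 10, 11, 12; the branches through steps 3 and 5 or 4 and 5 are equally long).

Steps most likely to fail

Step 10. The amide base may enolise the aldehyde instead, leading to intermolecular condensation. The closure may also run through a non-chelated transition state, or the aldolate may revert before it is acetylated; the required transition state carries a methyl/C1 1,3-diaxial contact, so either event would erode the sense at C6/C7. The fallback sets out from 18 and comes back at 21. TiCl4 and i-Pr2NEt in CH2Cl2 at −78 °C would form the chelated chlorotitanium enolate by soft enolisation, with the aldehyde activated on the same metal and no strong base present. Work-up would give the free aldol, (3S,4aR,6S,7S,8aS)-6-hydroxy-7-methyl-8-oxo-8a-(phenylselanyl)-3-[(E)-prop-1-en-1-yl]octahydro-1H-isochromen-7-yl TBS-everninate F1, which a separate acetylation (Ac2O, DMAP, pyridine, 0 °C) would convert into 21.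

Step 8. Three things may go wrong: 1,2-addition or reductive loss of the aroyloxy group, addition of the selenium electrophile to the propenyl alkene, and later transfer of selenium between enolates under the amide base of step 10. The fallback sets out from 14 and comes back at 23, with sulfur as the temporary group. The enolate from a stoichiometric cuprate of 15 (CuI, no Me3SiCl) would be quenched with PhSO2SPh to give the sulfide (2R)-1-{(3S,4S,6S)-4-[(1,3-dioxolan-2-yl)methyl]-3-(phenylsulfanyl)-6-[(E)-prop-1-en-1-yl]tetrahydro-2H-pyran-3-yl}-1-oxopropan-2-yl TBS-everninate F2. Hydrolysis as in step 9 would give the aldehyde (2R)-1-oxo-1-{(3S,4S,6S)-4-(2-oxoethyl)-3-(phenylsulfanyl)-6-[(E)-prop-1-en-1-yl]tetrahydro-2H-pyran-3-yl}propan-2-yl TBS-everninate F3. Aldol closure and acetylation as in step 10 would give (3S,4aS,6S,7S,8aS)-6-acetoxy-7-methyl-8-oxo-8a-(phenylsulfanyl)-3-[(E)-prop-1-en-1-yl]octahydro-1H-isochromen-7-yl TBS-everninate F4. Oxidation with mCPBA (1 equiv, −78 °C) would give the sulfoxide of F4, F5, whose thermolysis (toluene, 90 °C, CaCO3) would give 23.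

Step 6. Deprotonation next to the ether oxygen with [2,3]-Wittig rearrangement may compete with bromine–lithium exchange, and the vinyllithium may enolise 11 or attack its aryl ester. The fallback sets out from 5 and 11 and comes back at 13 without an organolithium. Reduction of 11 with i-Bu2AlH (CH2Cl2, −78 °C) would give the aldehyde (R)-1-oxopropan-2-yl TBS-everninate F6. Nozaki–Hiyama–Kishi coupling of vinyl bromide 5 with F6 (CrCl2, NiCl2 cat., DMF, rt) would give the allylic alcohol (2R)-4-({[(4S,5E)-hepta-1,5-dien-4-yl]oxy}methyl)-3-hydroxypent-4-en-2-yl TBS-everninate F7 as a mixture of carbinol epimers. Oxidation with Dess–Martin periodinane would give 13.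

Further compounds
F1 | step 10 | (3S,4aR,6S,7S,8aS)-6-hydroxy-7-methyl-8-oxo-8a-(phenylselanyl)-3-[(E)-prop-1-en-1-yl]octahydro-1H-isochromen-7-yl TBS-everninate | C/C=C/[C@@H]1C[C@@H]2[C@@](CO1)([Se]c1ccccc1)C(=O)[C@@](C)(OC(=O)c1c(C)cc(OC)cc1O[Si](C)(C)C(C)(C)C)[C@@H](O)C2
F2 | step 8 | (2R)-1-{(3S,4S,6S)-4-[(1,3-dioxolan-2-yl)methyl]-3-(phenylsulfanyl)-6-[(E)-prop-1-en-1-yl]tetrahydro-2H-pyran-3-yl}-1-oxopropan-2-yl TBS-everninate | C/C=C/[C@@H]1C[C@@H](CC2OCCO2)[C@](Sc2ccccc2)(CO1)C(=O)[C@@H](C)OC(=O)c1c(C)cc(OC)cc1O[Si](C)(C)C(C)(C)C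
F3 | step 8 | (2R)-1-oxo-1-{(3S,4S,6S)-4-(2-oxoethyl)-3-(phenylsulfanyl)-6-[(E)-prop-1-en-1-yl]tetrahydro-2H-pyran-3-yl}propan-2-yl TBS-everninate | C/C=C/[C@@H]1C[C@@H](CC=O)[C@](Sc2ccccc2)(CO1)C(=O)[C@@H](C)OC(=O)c1c(C)cc(OC)cc1O[Si](C)(C)C(C)(C)C
F4 | step 8 | (3S,4aS,6S,7S,8aS)-6-acetoxy-7-methyl-8-oxo-8a-(phenylsulfanyl)-3-[(E)-prop-1-en-1-yl]octahydro-1H-isochromen-7-yl TBS-everninate | C/C=C/[C@@H]1C[C@@H]2[C@@](CO1)(Sc1ccccc1)C(=O)[C@@](C)(OC(=O)c1c(C)cc(OC)cc1O[Si](C)(C)C(C)(C)C)[C@@H](OC(C)=O)C2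
F5 | step 8 | sulfoxide of F4 (configuration at sulfur undefined) | C/C=C/[C@@H]1C[C@@H]2[C@@](CO1)(S(=O)c1ccccc1)C(=O)[C@@](C)(OC(=O)c1c(C)cc(OC)cc1O[Si](C)(C)C(C)(C)C)[C@@H](OC(C)=O)C2
F6 | step 6 | (R)-1-oxopropan-2-yl TBS-everninate | C[C@@H](OC(=O)c1c(C)cc(OC)cc1O[Si](C)(C)C(C)(C)C)C=O
F7 | step 6 | (2R)-4-({[(4S,5E)-hepta-1,5-dien-4-yl]oxy}methyl)-3-hydroxypent-4-en-2-yl TBS-everninate (carbinol epimers) | C/C=C/[C@@H](OCC(=C)C(O)[C@@H](C)OC(=O)c1c(C)cc(OC)cc1O[Si](C)(C)C(C)(C)C)CC=C
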